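**Retrosynthetic overview**
- The target comes from its 4'-O-acetate by a neutral deacetylation in the last step.
- The C8–prenyl bond comes from a para-Claisen rearrangement (Claisen, then Cope; two [3,3] shifts) of the 5-O-prenyl ether of (2S)-4'-acetoxy-5-hydroxy-6,7-dimethoxyflavanone. The 6-OMe blocks the ortho position, so the prenyl group is relayed to C8 and the 5-OH is set free.
- The 6-OMe comes from 6-OH, and that from 6-CHO (Rieche formylation ortho to the chelated 5-OH, Dakin-type Baeyer–Villiger oxidation, O-methylation).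
- The 7-OMe and 4'-OAc groups come from two selective O-functionalisations of (2S)-naringenin.
- No ring is formed: rings A, B and C and the C2 (S) stereocentre are bought in (2S)-naringenin. Every step is neutral or acidic so that ring C never opens to the chalcone.

Assumption: (2S)-naringenin (the natural (−)-enantiomer from citrus) is bought enantiopure and its ee is confirmed by chiral HPLC before use.

**Route**

Step 1
Reactants: 1 (2S)-naringenin; 2 (trimethylsilyl)diazomethane
Product: 3 (2S)-sakuranetin [(2S)-5-hydroxy-2-(4-hydroxyphenyl)-7-methoxychroman-4-one]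
Conditions: TMSCHN2 (1.1 equiv, 2 M in hexanes), THF–MeOH 3:1, 0 °C to rt, 2 h
Reagents that add atoms: (trimethylsilyl)diazomethane, C[Si](C)(C)C=[N+]=[N-] (supplies the O-methyl carbon)
Why: Base-free diazoalkane O-methylation picks the 7-OH, a vinylogous acid (pKa about 7.5) far more acidic than the 4'-OH and the hydrogen-bonded 5-OH, and the neutral medium leaves the bought C2 (S) centre untouched.

Step 2
Reactants: 3 (2S)-sakuranetin; 4 acetic anhydride
Product: 5 4-[(2S)-5-hydroxy-7-methoxy-4-oxochroman-2-yl]phenyl acetate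
Conditions: Ac2O (1.1 equiv), pyridine (2 equiv), CH2Cl2, 0 °C, 1 h
Reagents that add atoms: acetic anhydride, CC(=O)OC(C)=O
Why: O-acylation of the only unhindered free phenol, since the 5-OH is locked in a hydrogen bond to C4=O and is not esterified at 0 °C; the acetate also deactivates ring B toward the next electrophilic step.

Step 3
Reactants: 5 4-[(2S)-5-hydroxy-7-methoxy-4-oxochroman-2-yl]phenyl acetate; 6 dichloromethyl methyl ether; 7 water
Product: 9 4-[(2S)-6-formyl-5-hydroxy-7-methoxy-4-oxochroman-2-yl]phenyl acetate, via chloro(methoxy)methyl adduct 8 (not isolated)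
Conditions: TiCl4 (4 equiv), Cl2CHOMe (1.5 equiv), CH2Cl2, −10 to 0 °C, 2 h; then ice-cold 1 M aq. HCl
Reagents that add atoms: dichloromethyl methyl ether, COC(Cl)Cl (formyl carbon); water, O (formyl oxygen on hydrolysis)
Why: Rieche formylation, in which the titanium phenoxide at O5 directs the oxocarbenium electrophile to its only free ortho position C6 (the site electrophiles attack in 5-hydroxy-7-alkoxyflavonoids), while the acidic medium cannot trigger the base-induced retro-oxa-Michael opening of ring C, so C2 stays S.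

Step 4
Reactants: 9 4-[(2S)-6-formyl-5-hydroxy-7-methoxy-4-oxochroman-2-yl]phenyl acetate; 10 mCPBA
Product: 12 4-[(2S)-5,6-dihydroxy-7-methoxy-4-oxochroman-2-yl]phenyl acetate, via 6-formate ester 11 (not isolated)
Conditions: mCPBA (1.15 equiv), CH2Cl2, 0 °C to rt; then MeOH, Et3N (0.1 equiv), 0 °C, 15 min, Ar
Reagents that add atoms: mCPBA, OOC(=O)c1cccc(Cl)c1 (the new 6-oxygen)
Why: Dakin-type Baeyer–Villiger oxidation, in which the electron-rich 2,6-dioxygenated aryl group migrates to oxygen while the deactivated C4 ketone is inert, and the very labile catechol monoformate is transesterified by methanol without loss of the aryl acetate.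

Step 5
Reactants: 12 4-[(2S)-5,6-dihydroxy-7-methoxy-4-oxochroman-2-yl]phenyl acetate; 2 (trimethylsilyl)diazomethane
Product: 13 4-[(2S)-5-hydroxy-6,7-dimethoxy-4-oxochroman-2-yl]phenyl acetate
Conditions: TMSCHN2 (1.3 equiv), iPr2NEt (1.3 equiv), MeCN–MeOH 9:1, 0 °C to rt, Ar
Reagents that add atoms: (trimethylsilyl)diazomethane, C[Si](C)(C)C=[N+]=[N-] (supplies the O-methyl carbon)
Why: Diazoalkane O-methylation is selective for the free 6-OH because the 5-OH is chelated to C4=O (the classical partial methylation pattern of 5,6,7-trioxygenated flavonoids), and the hindered amine at room temperature does not enolise the ketone.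

Step 6
Reactants: 13 4-[(2S)-5-hydroxy-6,7-dimethoxy-4-oxochroman-2-yl]phenyl acetate; 14 3-methylbut-2-en-1-ol (prenol)
Product: 15 4-[(2S)-6,7-dimethoxy-5-(3-methylbut-2-en-1-yloxy)-4-oxochroman-2-yl]phenyl acetate
Conditions: prenol (1.5 equiv), PPh3 (1.5 equiv), DIAD (1.5 equiv), THF, 0 °C to rt, 12 h
Reagents that add atoms: 3-methylbut-2-en-1-ol, CC(C)=CCO (the C5 prenyl unit)
Why: Mitsunobu etherification, in which the chelated phenol is acidic enough to protonate the betaine and attacks the primary allylic alkoxyphosphonium ion at CH2 (SN2, no allylic transposition) under essentially neutral conditions that keep C2 intact.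

Step 7
Reactants: 15 4-[(2S)-6,7-dimethoxy-5-(3-methylbut-2-en-1-yloxy)-4-oxochroman-2-yl]phenyl acetate
Product: 18 4-[(2S)-5-hydroxy-6,7-dimethoxy-8-(3-methylbut-2-en-1-yl)-4-oxochroman-2-yl]phenyl acetate, via ortho-dienone 16 (not isolated), via para-dienone 17 (not isolated)
Conditions: Eu(fod)3 (10 mol %), CHCl3, 60 °C, sealed tube, 16 h
Reagents that add atoms: none
Why: Lewis-acid-accelerated aromatic Claisen rearrangement followed by Cope rearrangement (para-Claisen): Eu(fod)3 chelates O5/C4=O, the first [3,3] shift delivers a 1,1-dimethylallyl group to the methoxy-blocked C6 to give a dienone that cannot tautomerise, the second [3,3] shift carries it to C8 with prenyl connectivity restored, and enolisation gives the 5-phenol; the transient sp3 centres at C6 and C8 vanish and C2 is not involved.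

Step 8
Reactants: 18 4-[(2S)-5-hydroxy-6,7-dimethoxy-8-(3-methylbut-2-en-1-yl)-4-oxochroman-2-yl]phenyl acetate
Product: 19 (2S)-5-hydroxy-2-(4-hydroxyphenyl)-6,7-dimethoxy-8-(3-methylbut-2-en-1-yl)chroman-4-one (CNP0104932.1)
Conditions: NH4OAc (10 equiv), MeOH–H2O 4:1, rt, 6 h
Reagents that add atoms: none
Why: Ammonium-acetate-mediated solvolysis (deacetylation) cleaves aryl acetates at about pH 7, so there is neither phenoxide-driven opening of ring C (racemisation at C2) nor acid-induced hydration of the prenyl alkene.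

**Compound list**

1 | (2S)-naringenin, (2S)-5,7-dihydroxy-2-(4-hydroxyphenyl)chroman-4-one | Oc1cc(O)c2c(c1)O[C@H](c1ccc(O)cc1)CC2=O | starting material
2 | (trimethylsilyl)diazomethane | C[Si](C)(C)C=[N+]=[N-] | starting material
3 | (2S)-sakuranetin, (2S)-5-hydroxy-2-(4-hydroxyphenyl)-7-methoxychroman-4-one | COc1cc(O)c2c(c1)O[C@H](c1ccc(O)cc1)CC2=O | intermediate
4 | acetic anhydride | CC(=O)OC(C)=O | starting material
5 | 4-[(2S)-5-hydroxy-7-methoxy-4-oxochroman-2-yl]phenyl acetate | COc1cc(O)c2c(c1)O[C@H](c1ccc(OC(C)=O)cc1)CC2=O | intermediate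
6 | dichloromethyl methyl ether | COC(Cl)Cl | starting material
7 | water | O | starting material
8 | chloro(methoxy)methyl adduct, 4-[(2S)-6-[chloro(methoxy)methyl]-5-hydroxy-7-methoxy-4-oxochroman-2-yl]phenyl acetate, not isolated | COC(Cl)c1c(O)c2c(cc1OC)O[C@H](c1ccc(OC(C)=O)cc1)CC2=O | intermediate
9 | 4-[(2S)-6-formyl-5-hydroxy-7-methoxy-4-oxochroman-2-yl]phenyl acetate | O=Cc1c(O)c2c(cc1OC)O[C@H](c1ccc(OC(C)=O)cc1)CC2=O | intermediate
10 | mCPBA, 3-chloroperoxybenzoic acid | OOC(=O)c1cccc(Cl)c1 | starting material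
11 | 6-formate ester, 4-[(2S)-6-(formyloxy)-5-hydroxy-7-methoxy-4-oxochroman-2-yl]phenyl acetate, not isolated | O=COc1c(O)c2c(cc1OC)O[C@H](c1ccc(OC(C)=O)cc1)CC2=O | intermediate
12 | 4-[(2S)-5,6-dihydroxy-7-methoxy-4-oxochroman-2-yl]phenyl acetate | Oc1c(O)c2c(cc1OC)O[C@H](c1ccc(OC(C)=O)cc1)CC2=O | intermediate
13 | 4-[(2S)-5-hydroxy-6,7-dimethoxy-4-oxochroman-2-yl]phenyl acetate | COc1c(O)c2c(cc1OC)O[C@H](c1ccc(OC(C)=O)cc1)CC2=O | intermediate
14 | 3-methylbut-2-en-1-ol (prenol) | CC(C)=CCO | starting material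
15 | 4-[(2S)-6,7-dimethoxy-5-(3-methylbut-2-en-1-yloxy)-4-oxochroman-2-yl]phenyl acetate | COc1c(OCC=C(C)C)c2c(cc1OC)O[C@H](c1ccc(OC(C)=O)cc1)CC2=O | intermediate
16 | ortho-dienone, 4-[(2S)-6,7-dimethoxy-6-(2-methylbut-3-en-2-yl)-4,5-dioxo-3,4,5,6-tetrahydro-2H-chromen-2-yl]phenyl acetate (both C6 epimers), not isolated | C=CC(C)(C)C1(OC)C(=O)C2=C(C=C1OC)O[C@H](c1ccc(OC(C)=O)cc1)CC2=O | intermediate
17 | para-dienone, 4-[(2S)-6,7-dimethoxy-8-(3-methylbut-2-en-1-yl)-4,5-dioxo-3,4,5,8-tetrahydro-2H-chromen-2-yl]phenyl acetate (both C8 epimers), not isolated | O=C1C(OC)=C(OC)C(CC=C(C)C)C2=C1C(=O)C[C@@H](c1ccc(OC(C)=O)cc1)O2 | intermediate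
18 | 4-[(2S)-5-hydroxy-6,7-dimethoxy-8-(3-methylbut-2-en-1-yl)-4-oxochroman-2-yl]phenyl acetate | COc1c(O)c2c(c(CC=C(C)C)c1OC)O[C@H](c1ccc(OC(C)=O)cc1)CC2=O | intermediate
19 | (2S)-5-hydroxy-2-(4-hydroxyphenyl)-6,7-dimethoxy-8-(3-methylbut-2-en-1-yl)chroman-4-one | COc1c(O)c2c(c(CC=C(C)C)c1OC)O[C@H](c1ccc(O)cc1)CC2=O | target

**Step count and risks**

Total step count: 8. Longest linear sequence: 8 (fully linear from 1). The ee of 19 should be checked by chiral HPLC against the value measured for 1.

The three steps most likely to fail: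

Step 3 (Rieche formylation). Ring A is deactivated by the titanium chelate, and C8 or ring B could compete with C6. The fallback sets out from compound 5 and first fixes the regiochemistry by halogenation. NIS (1.05 equiv) in DMF at rt iodinates ortho to the free 5-OH and gives 4-[(2S)-5-hydroxy-6-iodo-7-methoxy-4-oxochroman-2-yl]phenyl acetate F1. A neutral reductive carbonylation of the aryl iodide (Pd(PPh3)4 5 mol %, CO 3 bar, Bu3SnH added slowly, THF, 50 °C) then gives the aldehyde. The fallback comes back to the route at compound 9.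

Step 6 (Mitsunobu prenylation). The 5-OH is hydrogen-bonded and flanked by the 6-OMe group, so etherification may stall. The fallback sets out from compound 13 and forms the C8–prenyl bond by cross-coupling, without the ether. NIS with catalytic CF3CO2H in MeCN at 0 °C iodinates the only free position of ring A and gives 4-[(2S)-5-hydroxy-8-iodo-6,7-dimethoxy-4-oxochroman-2-yl]phenyl acetate F2. Base-free Stille coupling with tributyl(3-methylbut-2-en-1-yl)stannane (Pd(PPh3)4, DMF, 90 °C) then installs the prenyl group. The fallback comes back to the route at compound 18.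

Step 7 (Claisen–Cope). The Lewis acid may ionise the prenyl ether and simply return phenol 13, or the crowded first shift may be slow. The fallback sets out from compound 13 and uses an allyl group, which rearranges without fragmentation.
- Mitsunobu reaction with allyl alcohol (PPh3, DIAD, THF) gives 4-[(2S)-5-(allyloxy)-6,7-dimethoxy-4-oxochroman-2-yl]phenyl acetate F3.
- Heating (Eu(fod)3 10 mol %, PhCl, 100 °C, or neat o-dichlorobenzene at 180 °C) takes it through the 6-allyl-6-methoxy ortho-dienone F4 and the 8-allyl para-dienone F5, neither isolated, to 4-[(2S)-8-allyl-5-hydroxy-6,7-dimethoxy-4-oxochroman-2-yl]phenyl acetate F6.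
- Olefin cross-metathesis with excess 2-methylbut-2-ene (second-generation Grubbs catalyst, CH2Cl2, 40 °C) converts the allyl group into prenyl.

The fallback comes back to the route at compound 18.

**Further compounds**

F1 | step 3 | 4-[(2S)-5-hydroxy-6-iodo-7-methoxy-4-oxochroman-2-yl]phenyl acetate | COc1cc2c(c(O)c1I)C(=O)C[C@@H](c1ccc(OC(C)=O)cc1)O2
F2 | step 6 | 4-[(2S)-5-hydroxy-8-iodo-6,7-dimethoxy-4-oxochroman-2-yl]phenyl acetate | COc1c(O)c2c(c(I)c1OC)O[C@H](c1ccc(OC(C)=O)cc1)CC2=O
F3 | step 7 | 4-[(2S)-5-(allyloxy)-6,7-dimethoxy-4-oxochroman-2-yl]phenyl acetate | COc1c(OCC=C)c2c(cc1OC)O[C@H](c1ccc(OC(C)=O)cc1)CC2=O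
F4 | step 7 | 6-allyl-6-methoxy ortho-dienone, 4-[(2S)-6-allyl-6,7-dimethoxy-4,5-dioxo-3,4,5,6-tetrahydro-2H-chromen-2-yl]phenyl acetate | C=CCC1(OC)C(=O)C2=C(C=C1OC)O[C@H](c1ccc(OC(C)=O)cc1)CC2=O
F5 | step 7 | 8-allyl para-dienone, 4-[(2S)-8-allyl-6,7-dimethoxy-4,5-dioxo-3,4,5,8-tetrahydro-2H-chromen-2-yl]phenyl acetate | O=C1C(OC)=C(OC)C(CC=C)C2=C1C(=O)C[C@@H](c1ccc(OC(C)=O)cc1)O2
F6 | step 7 | 4-[(2S)-8-allyl-5-hydroxy-6,7-dimethoxy-4-oxochroman-2-yl]phenyl acetate | COc1c(O)c2c(c(CC=C)c1OC)O[C@H](c1ccc(OC(C)=O)cc1)CC2=O
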